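## Structural features

The target is a 24-membered macrocyclic bis-lactam: a spermidine chain (N1, three CH2, N4, four CH2, N8) acylated on both primary nitrogens by two (E)-cinnamoyl units whose arenes are joined through one diaryl ether oxygen. Ring B is a para-phenylene that carries the ether oxygen at one end and the N1 cinnamoyl at the other. Ring A is catechol-derived: the N8 cinnamoyl sits at C1, the ether oxygen at C3 (meta to the vinyl group) and the hydrogen sulfate on the oxygen at C4 (para to the vinyl group). There is no stereocentre; the only stereo-elements are the two E double bonds, which are sensitive to light. The fragile groups are the aryl sulfate monoester (lost in acid, stable to base), the secondary amine N4 (it would be N-sulfonated, adds to acrylamides and binds palladium) and the cinnamamides as Michael acceptors. The real difficulties are closing the large ring, telling N1 from N8 of the triamine, and ordering the endgame so that sulfur goes onto oxygen only and N4 is then freed without acid. The key step exploits the aryl–CH=CH–C(=O)–N8 unit on ring A: the bond from C1 of ring A to the β-carbon is made from an aryl bromide and an N8 acrylamide.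

## Logic of the disconnections

18 to 17: the N4–C(=O)CF3 bond of a protecting group is cut. A base-labile acyl group on N4 is chosen because the sulfate monoester tolerates carbonate in aqueous methanol but not the acid that a carbamate would need. The gain is an endgame with no protected sulfate diester. The demand is that the two secondary cinnamamides stay inert while the far more electrophilic trifluoroacetamide is cleaved.

17 to 16: the O–S bond is cut. Sulfation is placed after the ring closure so that no sulfate has to survive palladium, amine base and heat. The demand is a single free phenol and a non-nucleophilic N4, both of which 16 provides.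

16 to 15: the O–Si bond is cut. The silyl ether keeps the phenol neutral and away from palladium in the ring closure and comes off with buffered fluoride without touching the N4 acyl group.

15 to 14: the bond from C1 of ring A to the β-carbon of the N8 cinnamamide is cut, opening the 24-membered ring to an aryl bromide and a terminal acrylamide. The cut removes the only ring that is hard to make and leaves a linear, modular precursor. It requires one oxidative-addition site, a terminal alkene that inserts much faster than the internal one, and E-selective elimination. In 14 the bromide is para to the silyloxy group and meta to the ether oxygen and the acrylamide is on the nitrogen of the four-carbon arm, so the ring that forms has 24 members and the substitution pattern of 15.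

14 to 7 and 11 (through 12 and 13): the N1–C(=O) amide bond and the N4–C(=O)CF3 bond are cut. The trifluoroacetyl group must go on after N1 is acylated, because next to a free N1 amine it would shift from N4 to N1 through a six-membered intermediate. A triamine that carries both the acrylamide and a free primary amine is never handled as a free base: 11 is a stable bis-ammonium salt, freed only in the presence of the active ester 12. The demand is acylation of the primary N1 in preference to the secondary N4, followed by capping of N4 in the same flask.

11 to 10 to 8 and 9: the two carbamate groups and the N8–C(=O) bond are cut. The N1/N8 problem cannot be solved on the free triamine, so it is solved by starting from 8, in which only N8 is free. Acylation with 9 then needs no selectivity, and acid gives 11 directly as its salt.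

7 to 5 (through 6): the O–Si bond is cut. Silylating before the amide coupling keeps the phenol out of the active-ester chemistry. The demand is that the silyl ester formed alongside is cleaved selectively.

5 to 3 (through 4): the aryl C–O bond of the phenol is traced to an aryl C–CHO bond by oxygen insertion, and the acid to its methyl ester. The formyl group is thus used twice, first to activate the fluoride of 2 and then as the latent phenol. The demand is aryl rather than hydride migration, and an oxidant that spares the enoate.

3 to 1 and 2: the diaryl ether C–O bond is cut. Both partners are catalogue compounds. The fluoride ortho to the formyl group must be displaced and the bromide para to it must stay.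

## Other disconnections considered

Alternative 1: The cut removes two C–C bonds of ring B, so that ring B is built instead of bought. The ynol ether A2 (ring A with an ethynyloxy group, its phenol as a methoxymethyl ether and its future cinnamoyl carbon as a dioxolane) would add to the electron-poor pyranone A3 (methyl coumalate) in an inverse-demand [4+2] cycloaddition, and loss of CO2 from the bicyclic adduct would give the para-aryloxy benzoate A1.
- In its favour: the regiochemistry follows from the polarisation of both partners (the nucleophilic alkyne carbon bonds to C6 of A3), and no metal or halide is needed. The ring A oxygen pattern is present from the start, so no Baeyer–Villiger step is required; on this point it is the better plan.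
- Against it here: the diaryl ether of this target is unhindered and comes in one SNAr step from 1 and 2, whereas A2 needs several steps and is a sensitive ynol ether. A1 is a benzoate, so ring B still needs reduction, oxidation and olefination to gain two carbons, and ring A needs deacetalisation and a second olefination. The cut also says nothing about how the 24-membered ring is closed.
- Comparison: it is mechanistically sound and equal in selectivity, but it answers a question (aryl ether formation) that is not the hard one here. It should reach the stage of 5 some five or six steps later than the chosen plan.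

Alternative 2: The cut is the N1–C(=O) bond of the ring B cinnamamide, traced back to an isomer, the 20-membered lactam A5, in which that acyl group sits on N4 and N1 hangs free on its three-carbon arm. In the forward sense N1 would attack the tertiary amide carbonyl through a six-membered tetrahedral intermediate and expel N4, giving the ring-enlarged A4.
- In its favour: the ring closed by conventional means is smaller, the acyl shift trades a tertiary amide for a secondary one, and no metal is involved. N4 is freed by the key step itself, which spares one deprotection; on that count it is the equal of the chosen plan or better.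
- Against it here: a tertiary cinnamamide is a poor acyl donor, and such translactamisations normally need an amide-anion base. Under that base the N8–H amide is deprotonated first and the cinnamoyl units are exposed to conjugate addition. The equilibrium between a 20- and a 24-membered ring is not obviously one-sided. A5 is no easier to make than 14, since it needs its own macrocyclisation and an N4-selective acylation with N1 masked. The free N4 of A4 must be masked again before the phenol can be sulfated.
- Comparison: it is less certain mechanistically, the nitrogens must be told apart just as in the chosen plan, and the sequence after A4 (unmask phenol, mask N4, sulfate, unmask N4) is longer.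

Alternative 3: The cut is the N4–CH2 bond of the four-carbon arm. The open-chain A7 carries a 2-nitrobenzenesulfonamide N–H on the three-carbon side and a primary alcohol at the end of the N8 butyl chain; redox condensation under Mitsunobu conditions would close the ring to A6.
- In its favour: the sulfonamide is acidic enough, and this kind of closure has the best precedent of the four for macrocyclic polyamine lactams. Both E alkenes are in place before the ring is closed, and the triamine is assembled from two simple amines, so no N1/N8 problem arises. The sulfonyl group activates N4 for the closure and masks it during sulfation, and a thiolate removes it under conditions an aryl sulfate tolerates. On precedent for the ring closure and on protecting-group logic it is the equal of the chosen plan or better.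
- Against it here: A7 holds two different cinnamic acid units on one diaryl ether, so two carboxyl groups must be told apart and coupled in turn, which lengthens the linear sequence. The activated 4-(acylamino)butanol can close onto its own amide to a five-membered ring in competition with the slow 24-membered closure. The acetal on the phenol needs acid, and thiolate can add reversibly to the cinnamamides at the end.
- Comparison: this is a serious competitor with an endgame of similar length. The chosen plan draws the ring A cinnamoyl carbons from 9 in the ring-closing event itself, which differentiates the two acyl units automatically and should save an estimated two to four steps.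

Key step: step 7

Assumptions: 8 (N1,N4-bis-Boc-spermidine, free 4-aminobutyl terminus) is taken as a catalogue reagent. The target is drawn as the neutral hydrogen sulfate and should be isolated as its inner salt (N4 ammonium, sulfate anion), which is the same compound.

## Route

Step 1
Reactants: 1 methyl (E)-3-(4-hydroxyphenyl)prop-2-enoate (methyl p-coumarate); 2 4-bromo-2-fluorobenzaldehyde
Product: 3 methyl (E)-3-[4-(5-bromo-2-formylphenoxy)phenyl]prop-2-enoate
Conditions: K2CO3, DMF, 90 °C
Reagents that add atoms: none
Why: Nucleophilic aromatic substitution through a Meisenheimer adduct; the fluoride ortho to the formyl group is displaced by the phenoxide, while the bromide para to it is a far poorer leaving group in this addition–elimination and stays.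

Step 2
Reactants: 3 methyl (E)-3-[4-(5-bromo-2-formylphenoxy)phenyl]prop-2-enoate
Product: 5 (E)-3-[4-(5-bromo-2-hydroxyphenoxy)phenyl]prop-2-enoic acid, via aryl formate 4 (not isolated)
Conditions: mCPBA, CH2Cl2, rt; Na2S2O3/NaHCO3 wash; then LiOH, THF/MeOH/H2O, rt; HCl to pH 2
Reagents that add atoms: 3-chloroperoxybenzoic acid, O=C(OO)c1cccc(Cl)c1; lithium hydroxide, [Li+].[OH-]
Why: Baeyer–Villiger (Dakin-type) oxidation, in which the ring bearing the ortho aryloxy donor migrates in preference to hydride; a peracid in CH2Cl2 is used instead of alkaline peroxide so that the enoate is not epoxidised. Hydroxide then cleaves the formate and the methyl ester in the same operation.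

Step 3
Reactants: 5 (E)-3-[4-(5-bromo-2-hydroxyphenoxy)phenyl]prop-2-enoic acid
Product: 7 (E)-3-{4-[5-bromo-2-(triisopropylsilyloxy)phenoxy]phenyl}prop-2-enoic acid, via bis-silylated ester 6 (not isolated)
Conditions: i-Pr3SiCl (2.5 equiv), imidazole, DMF, rt; then K2CO3, THF/MeOH/H2O, 0 °C, short; citric acid
Reagents that add atoms: triisopropylsilyl chloride, CC(C)[Si](Cl)(C(C)C)C(C)C
Why: Exhaustive O-silylation followed by selective solvolysis of the silyl ester, which is far more labile to mild aqueous base than the hindered aryl silyl ether. This is the standard way to an O-silylated hydroxycinnamic acid.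

Step 4
Reactants: 8 N1,N4-bis-Boc-spermidine (tert-butyl N-(4-aminobutyl)-N-{3-[(tert-butoxycarbonyl)amino]propyl}carbamate); 9 acryloyl chloride
Product: 10 tert-butyl N-[4-(prop-2-enoylamino)butyl]-N-{3-[(tert-butoxycarbonyl)amino]propyl}carbamate
Conditions: Et3N, CH2Cl2, −20 → 0 °C
Reagents that add atoms: none
Why: N-acylation of the only free amine (N8) by an acid chloride; low temperature and slow addition suppress aza-Michael addition to the new acrylamide.

Step 5
Reactants: 10 tert-butyl N-[4-(prop-2-enoylamino)butyl]-N-{3-[(tert-butoxycarbonyl)amino]propyl}carbamate
Product: 11 N-{4-[(3-aminopropyl)amino]butyl}prop-2-enamide bis(trifluoroacetate)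
Conditions: TFA/CH2Cl2 (1:3), 0 °C → rt; evaporation, toluene co-evaporation
Reagents that add atoms: trifluoroacetic acid, OC(=O)C(F)(F)F
Why: Acidolysis of both tert-butyl carbamates; the acrylamide is inert to acid, and the product is kept as the bis-ammonium salt, in which neither nitrogen can add to the acrylamide.

Step 6
Reactants: 7 (E)-3-{4-[5-bromo-2-(triisopropylsilyloxy)phenoxy]phenyl}prop-2-enoic acid; 11 N-{4-[(3-aminopropyl)amino]butyl}prop-2-enamide bis(trifluoroacetate)
Product: 14 (E)-3-{4-[5-bromo-2-(triisopropylsilyloxy)phenoxy]phenyl}-N-(3-{[4-(prop-2-enoylamino)butyl](trifluoroacetyl)amino}propyl)prop-2-enamide, via succinimidyl ester 12 (not isolated), via N4-unprotected amide 13 (not isolated)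
Conditions: EDC·HCl, HOSu, CH2Cl2, rt; added to 11 (slight excess), i-Pr2NEt, MeCN/CH2Cl2, −20 → 0 °C; then (CF3CO)2O, 0 °C
Reagents that add atoms: trifluoroacetic anhydride, O=C(OC(=O)C(F)(F)F)C(F)(F)F
Why: Active-ester amidation; a succinimidyl ester acylates the unhindered primary N1 amine in preference to the secondary, doubly alkylated N4, the established selectivity for polyamines. The remaining N4–H is then trifluoroacetylated in the same flask, before it can add to the acrylamide and after the point at which an N4-to-N1 acyl shift is possible.

Step 7
Reactants: 14 (E)-3-{4-[5-bromo-2-(triisopropylsilyloxy)phenoxy]phenyl}-N-(3-{[4-(prop-2-enoylamino)butyl](trifluoroacetyl)amino}propyl)prop-2-enamide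
Product: 15 the 24-membered (E,E)-macrocycle with N4 trifluoroacetyl and ring A O-triisopropylsilyl groups (ring A C1 bonded to the β-carbon of the N8 cinnamamide)
Conditions: Pd2(dba)3 (cat.), [HP(t-Bu)3]BF4, Cy2NMe, 1,4-dioxane, 90 °C, 2 mM, slow addition of 14, exclusion of light
Reagents that add atoms: none
Why: Intramolecular Mizoroki–Heck reaction, the closest known type being macrocyclising Heck couplings of aryl halides with acrylamides and acrylates. Zerovalent palladium bearing one P(t-Bu)3 inserts into the only C–Br bond of 14, which lies para to the silyloxy group on ring A. The arylpalladium bromide adds syn across the acrylamide with the aryl group going to the unsubstituted terminal carbon, as the polarisation of the acrylamide and the smaller steric demand dictate. Syn β-hydride elimination from the rotamer with aryl and carboxamide anti gives the E alkene, and Cy2NMe takes up HBr to return zerovalent palladium. The ring closes in the 24-endo-trig mode, both alkene carbons ending inside the ring. No stereocentre is formed; the one new stereo-element, the E double bond, is fixed by the syn-addition/syn-elimination sequence and by the thermodynamic preference of the cinnamamide. The step needs ring closure to beat intermolecular coupling and needs insertion of the acrylamide, not of the existing cinnamamide: high dilution with slow addition secures the first; the much slower insertion of a 1,2-disubstituted alkene and the pre-organisation by the rigid diaryl ether and E cinnamamide secure the second. The silyl ether and the trifluoroacetamide keep the phenol and N4 from binding palladium or adding to the acrylamide.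

Step 8
Reactants: 15 the N4-trifluoroacetyl, O-triisopropylsilyl macrocycle
Product: 16 the N4-trifluoroacetyl macrocycle with the free ring A phenol
Conditions: Bu4NF, AcOH (1:1), THF, 0 °C
Reagents that add atoms: none
Why: Fluoride-induced cleavage of an aryl silyl ether; buffering with acetic acid keeps the medium from becoming basic enough to attack the trifluoroacetamide.

Step 9
Reactants: 16 the N4-trifluoroacetyl macrocycle with the free ring A phenol
Product: 17 sodium salt of the ring A aryl sulfate of the N4-trifluoroacetyl macrocycle
Conditions: SO3·pyridine, pyridine, 40 °C; aq NaHCO3; C18 silica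
Reagents that add atoms: sulfur trioxide–pyridine complex, [O-]S(=O)(=O)[n+]1ccccc1; sodium hydrogencarbonate, [Na+].OC([O-])=O
Why: O-sulfonation of a phenol by an amine–sulfur trioxide complex; the phenol is the only nucleophile, since N4 is acylated and secondary amide N–H groups do not react under these conditions.

Step 10
Reactants: 17 sodium salt of the ring A aryl sulfate of the N4-trifluoroacetyl macrocycle
Product: 18 the target, CID124202369 (24-membered (E,E)-bis-cinnamoyl spermidine lactam with free N4 and the ring A hydrogen sulfate)
Conditions: K2CO3, MeOH/H2O (4:1), rt; AcOH to pH 6; C18 silica (H2O/MeCN), amber glassware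
Reagents that add atoms: none
Why: Base solvolysis of a tertiary trifluoroacetamide, whose carbonyl is far more electrophilic than the two conjugated secondary amides. Aryl sulfate monoester anions are inert to carbonate, so the sulfate never meets acid stronger than acetic acid.

## Compound list

1 | methyl (E)-3-(4-hydroxyphenyl)prop-2-enoate | COC(=O)/C=C/c1ccc(O)cc1 | starting material
2 | 4-bromo-2-fluorobenzaldehyde | O=Cc1ccc(Br)cc1F | starting material
3 | methyl (E)-3-[4-(5-bromo-2-formylphenoxy)phenyl]prop-2-enoate | COC(=O)/C=C/c1ccc(cc1)Oc1cc(Br)ccc1C=O | intermediate
4 | methyl (E)-3-{4-[5-bromo-2-(formyloxy)phenoxy]phenyl}prop-2-enoate (not isolated) | COC(=O)/C=C/c1ccc(cc1)Oc1cc(Br)ccc1OC=O | intermediate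
5 | (E)-3-[4-(5-bromo-2-hydroxyphenoxy)phenyl]prop-2-enoic acid | OC(=O)/C=C/c1ccc(cc1)Oc1cc(Br)ccc1O | intermediate
6 | triisopropylsilyl (E)-3-{4-[5-bromo-2-(triisopropylsilyloxy)phenoxy]phenyl}prop-2-enoate (not isolated) | CC(C)[Si](C(C)C)(C(C)C)OC(=O)/C=C/c1ccc(cc1)Oc1cc(Br)ccc1O[Si](C(C)C)(C(C)C)C(C)C | intermediate
7 | (E)-3-{4-[5-bromo-2-(triisopropylsilyloxy)phenoxy]phenyl}prop-2-enoic acid | OC(=O)/C=C/c1ccc(cc1)Oc1cc(Br)ccc1O[Si](C(C)C)(C(C)C)C(C)C | intermediate
8 | N1,N4-bis-Boc-spermidine, tert-butyl N-(4-aminobutyl)-N-{3-[(tert-butoxycarbonyl)amino]propyl}carbamate | NCCCCN(C(=O)OC(C)(C)C)CCCNC(=O)OC(C)(C)C | starting material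
9 | acryloyl chloride | C=CC(Cl)=O | starting material
10 | tert-butyl N-[4-(prop-2-enoylamino)butyl]-N-{3-[(tert-butoxycarbonyl)amino]propyl}carbamate | C=CC(=O)NCCCCN(C(=O)OC(C)(C)C)CCCNC(=O)OC(C)(C)C | intermediate
11 | N-{4-[(3-aminopropyl)amino]butyl}prop-2-enamide bis(trifluoroacetate) | C=CC(=O)NCCCCNCCCN.OC(=O)C(F)(F)F.OC(=O)C(F)(F)F | intermediate
12 | 2,5-dioxopyrrolidin-1-yl (E)-3-{4-[5-bromo-2-(triisopropylsilyloxy)phenoxy]phenyl}prop-2-enoate (not isolated) | O=C1CCC(=O)N1OC(=O)/C=C/c1ccc(cc1)Oc1cc(Br)ccc1O[Si](C(C)C)(C(C)C)C(C)C | intermediate
13 | (E)-3-{4-[5-bromo-2-(triisopropylsilyloxy)phenoxy]phenyl}-N-[3-({4-[(prop-2-enoyl)amino]butyl}amino)propyl]prop-2-enamide (not isolated) | C=CC(=O)NCCCCNCCCNC(=O)/C=C/c1ccc(cc1)Oc1cc(Br)ccc1O[Si](C(C)C)(C(C)C)C(C)C | intermediate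
14 | (E)-3-{4-[5-bromo-2-(triisopropylsilyloxy)phenoxy]phenyl}-N-(3-{[4-(prop-2-enoylamino)butyl](trifluoroacetyl)amino}propyl)prop-2-enamide | C=CC(=O)NCCCCN(C(=O)C(F)(F)F)CCCNC(=O)/C=C/c1ccc(cc1)Oc1cc(Br)ccc1O[Si](C(C)C)(C(C)C)C(C)C | intermediate
15 | 24-membered (E,E)-macrocycle, N4-trifluoroacetyl, ring A O-triisopropylsilyl | O=C1/C=C/c2ccc(O[Si](C(C)C)(C(C)C)C(C)C)c(c2)Oc2ccc(cc2)/C=C/C(=O)NCCCN(C(=O)C(F)(F)F)CCCCN1 | intermediate
16 | 24-membered (E,E)-macrocycle, N4-trifluoroacetyl, free ring A phenol | O=C1/C=C/c2ccc(O)c(c2)Oc2ccc(cc2)/C=C/C(=O)NCCCN(C(=O)C(F)(F)F)CCCCN1 | intermediate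
17 | sodium salt of the ring A aryl sulfate of the N4-trifluoroacetyl macrocycle | O=C1/C=C/c2ccc(OS(=O)(=O)[O-])c(c2)Oc2ccc(cc2)/C=C/C(=O)NCCCN(C(=O)C(F)(F)F)CCCCN1.[Na+] | intermediate
18 | CID124202369, the macrocyclic hydrogen sulfate with free N4 | O=C1/C=C/c2ccc(OS(=O)(=O)O)c(c2)Oc2ccc(cc2)/C=C/C(=O)NCCCNCCCCN1 | target

## Step count and least certain steps

Total: 10 steps. Longest linear sequence: 8 steps (1, 2, 3, 6, 7, 8, 9, 10); the amine branch (4, 5) has 2.

**Step 7 (key step).**
- What may go wrong: intermolecular Heck coupling to oligomers may outrun the ring closure at any practical dilution. Once olefin insertion is slow, reduction of the C–Br bond or decay of the ligand-poor catalyst to palladium black can take over.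
- Fallback: the ring-closing bond is changed from aryl–Cβ to Cα=Cβ. Setting out from 14, Stille coupling with Bu3SnCH=CH2 (Pd(PPh3)4, toluene, 100 °C, no base, so that the Heck pathway stays shut) should give the 5-vinyl analogue of 14, (E)-3-{4-[5-ethenyl-2-(triisopropylsilyloxy)phenoxy]phenyl}-N-(3-{[4-(prop-2-enoylamino)butyl](trifluoroacetyl)amino}propyl)prop-2-enamide F1. Ring-closing metathesis of F1 with the second-generation Hoveyda–Grubbs catalyst RuCl2(H2IMes)(=CH–C6H4-2-O-i-Pr) in toluene at 80 °C under high dilution should load the carbene on the styrene, close onto the acrylamide with loss of ethene, and come back to the route at 15.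

**Step 6.**
- What may go wrong: loss of site selectivity (acylation of the secondary N4 amine as well as N1), and conjugate addition of the liberated amines to the acrylamide before N4 is capped.
- Fallback: the selectivity question is removed by tying N1 and N4 together. Setting out from 11, free-basing with K2CO3 and condensation with one equivalent of aqueous formaldehyde should give the six-membered aminal N-[4-(1,3-diazinan-1-yl)butyl]prop-2-enamide F2. In F2 only one N–H is left, and acylation of F2 with 12 should give the N1-acylated aminal N-[4-(3-{(E)-3-[4-(5-bromo-2-(triisopropylsilyloxy)phenoxy)phenyl]prop-2-enoyl}-1,3-diazinan-1-yl)butyl]prop-2-enamide F3. Heating F3 with malonic acid and pyridine in ethanol removes the methylene bridge by Knoevenagel trapping and comes back to the route at 13, which is capped with (CF3CO)2O to 14 as in step 6.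

**Step 2.**
- What may go wrong: migration of hydride instead of the bromo-substituted aryl group in the peracid adduct, which leads to the benzoic acid, or slow epoxidation of the enoate on prolonged exposure.
- Fallback: the phenol oxygen is brought in with the coupling partner. Setting out from 1, Chan–Lam coupling with (5-bromo-2-methoxyphenyl)boronic acid (Cu(OAc)2 (cat.), pyridine, 4 Å molecular sieves, CH2Cl2, air, rt) should give methyl (E)-3-[4-(5-bromo-2-methoxyphenoxy)phenyl]prop-2-enoate F4. Treatment of F4 with BBr3 (CH2Cl2, −78 → 0 °C) should cleave the methyl ether to methyl (E)-3-[4-(5-bromo-2-hydroxyphenoxy)phenyl]prop-2-enoate F5, and saponification of F5 with LiOH in THF/MeOH/H2O comes back to the route at 5.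

**Step 9.**
- What may go wrong: incomplete O-sulfonation of the phenol, which is flanked by the aryloxy group, and losses of the polar salt during isolation from pyridine and inorganic sulfate.
- Fallback: the sulfate is introduced as a neutral diester that can be purified on silica. Setting out from 16, deprotonation of the phenol with one equivalent of NaN(SiMe3)2 (THF, −78 °C) and reaction with 2,2-dimethylpropyl chlorosulfate should give the 2,2-dimethylpropyl aryl sulfate diester of the N4-trifluoroacetyl macrocycle F6. Heating F6 with NaN3 in DMF at 70 °C removes the neopentyl group by SN2 attack at carbon and comes back to the route at 17.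

## Further compounds

F1 | step 7 | (E)-3-{4-[5-ethenyl-2-(triisopropylsilyloxy)phenoxy]phenyl}-N-(3-{[4-(prop-2-enoylamino)butyl](trifluoroacetyl)amino}propyl)prop-2-enamide | C=CC(=O)NCCCCN(C(=O)C(F)(F)F)CCCNC(=O)/C=C/c1ccc(cc1)Oc1cc(C=C)ccc1O[Si](C(C)C)(C(C)C)C(C)C
F2 | step 6 | N-[4-(1,3-diazinan-1-yl)butyl]prop-2-enamide | C=CC(=O)NCCCCN1CCCNC1
F3 | step 6 | N-[4-(3-{(E)-3-[4-(5-bromo-2-(triisopropylsilyloxy)phenoxy)phenyl]prop-2-enoyl}-1,3-diazinan-1-yl)butyl]prop-2-enamide | C=CC(=O)NCCCCN1CCCN(C1)C(=O)/C=C/c1ccc(cc1)Oc1cc(Br)ccc1O[Si](C(C)C)(C(C)C)C(C)C
F4 | step 2 | methyl (E)-3-[4-(5-bromo-2-methoxyphenoxy)phenyl]prop-2-enoate | COC(=O)/C=C/c1ccc(cc1)Oc1cc(Br)ccc1OC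
F5 | step 2 | methyl (E)-3-[4-(5-bromo-2-hydroxyphenoxy)phenyl]prop-2-enoate | COC(=O)/C=C/c1ccc(cc1)Oc1cc(Br)ccc1O
F6 | step 9 | 2,2-dimethylpropyl aryl sulfate diester of the N4-trifluoroacetyl macrocycle | O=C1/C=C/c2ccc(OS(=O)(=O)OCC(C)(C)C)c(c2)Oc2ccc(cc2)/C=C/C(=O)NCCCN(C(=O)C(F)(F)F)CCCCN1
A1 | alternative 1 | methyl 4-[5-(1,3-dioxolan-2-yl)-2-(methoxymethoxy)phenoxy]benzoate | COC(=O)c1ccc(cc1)Oc1cc(ccc1OCOC)C1OCCO1
A2 | alternative 1 | 2-[3-(ethynyloxy)-4-(methoxymethoxy)phenyl]-1,3-dioxolane | C#COc1cc(ccc1OCOC)C1OCCO1
A3 | alternative 1 | methyl 2-oxo-2H-pyran-5-carboxylate (methyl coumalate) | COC(=O)C1=COC(=O)C=C1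
A4 | alternative 2 | 24-membered macrocycle, ring A O-(4-methoxybenzyl), free N4 | O=C1/C=C/c2ccc(OCc3ccc(OC)cc3)c(c2)Oc2ccc(cc2)/C=C/C(=O)NCCCNCCCCN1
A5 | alternative 2 | 20-membered lactam with the ring B cinnamoyl on N4 and a pendant 3-aminopropyl group | O=C1/C=C/c2ccc(OCc3ccc(OC)cc3)c(c2)Oc2ccc(cc2)/C=C/C(=O)N(CCCN)CCCCN1
A6 | alternative 3 | 24-membered macrocycle, N4-(2-nitrobenzenesulfonyl), ring A O-methoxymethyl | O=C1/C=C/c2ccc(OCOC)c(c2)Oc2ccc(cc2)/C=C/C(=O)NCCCN(S(=O)(=O)c3ccccc3[N+](=O)[O-])CCCCN1
A7 | alternative 3 | open-chain N8-(4-hydroxybutyl) amide with the N4 2-nitrobenzenesulfonamide N–H | OCCCCNC(=O)/C=C/c1ccc(OCOC)c(c1)Oc1ccc(cc1)/C=C/C(=O)NCCCNS(=O)(=O)c1ccccc1[N+](=O)[O-]
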